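**Direct plan and its weak points**

A direct plan would make the ring-B chloromethyl ketone A2 from dibromide A1 by two bromine–lithium exchanges (prenylation, then Weinreb acylation), O-alkylate salicylaldehyde A3 with it to keto-aldehyde A4, close ring C by a carbene-catalysed crossed benzoin reaction to ketol A5, dehydrate to A6 and remove three MOM groups with acid.
Its weakest steps would be: the first bromine–lithium exchange on A1, which would have to tell two bromines apart by chelation alone; the benzoin closure of A4, an acyl-anion addition to a hindered ketone against competing aldol and aryloxide-loss pathways; and the acidic end game, in which SOCl2 and then HCl would meet a prenyl group ortho to a phenol (HCl addition, chroman formation).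

**New strategy**

The route exploits that ring C with its C3-bound ring B is a rearranged chalcone. As in isoflavone biosynthesis, the C3–C1' bond is made by shifting ring B from C2 to C3 of chalcone 6, which holds all fifteen skeletal carbons and a bromine at C5'. Tl(NO3)3 in methanol should trigger this 1,2-shift, and acid then closes ring C through O1–C2 and frees every phenol in the same operation. The bromine survives the oxidation; the prenyl group is coupled on afterwards and the phenols are unmasked with methanol and carbonate. No bromine–lithium exchange chooses between two bromines, no benzoin or ketol dehydration occurs, and no acid meets the prenyl group.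

Key step: step 4

Assumption: compounds 1 and 3 are taken as purchasable (3 is otherwise one demethylation away from 5-bromovanillin); the transient stereocentres in 5, 7 and 8 are racemic and vanish before compound 9, and the target is achiral.

**Route**

Step 1
Reactants: 1 1-(2,4-dihydroxy-6-methoxyphenyl)ethan-1-one
Product: 2 1-[2-methoxy-4,6-bis(methoxymethoxy)phenyl]ethan-1-one
Conditions: NaH (2.3 equiv), MOMCl (2.5 equiv), DMF, 0 °C → rt
Reagents that add atoms: chloromethyl methyl ether (MOMCl), COCCl
Why: Williamson-type O-alkylation (SN2 at the α-chloro ether) of both sodium phenoxides should go to completion because NaH also deprotonates the hydroxyl that is hydrogen-bonded to the ketone, and the two acetals keep ring A non-phenolic through condensation and oxidation and block aurone or flavanone formation at the 2-oxygen.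

Step 2
Reactants: 3 3-bromo-4,5-dihydroxybenzaldehyde
Product: 4 7-bromo-2,2-diphenyl-1,3-benzodioxole-5-carbaldehyde
Conditions: Ph2CCl2 (1.3 equiv), Ph2O, 175 °C, N2 stream
Reagents that add atoms: dichlorodiphenylmethane, ClC(Cl)(c1ccccc1)c1ccccc1
Why: Thermal ketalisation of the catechol with the benzhydrylic gem-dichloride (twofold SN1-type substitution with loss of HCl) should give the diphenylmethylene ketal, which is stable to hydroxide and whose five-membered ring holds the oxygen para to the future migrating carbon in conjugation in spite of the ortho bromine.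

Step 3
Reactants: 2 1-[2-methoxy-4,6-bis(methoxymethoxy)phenyl]ethan-1-one; 4 7-bromo-2,2-diphenyl-1,3-benzodioxole-5-carbaldehyde (1.05 equiv)
Product: 6 (E)-3-(7-bromo-2,2-diphenyl-1,3-benzodioxol-5-yl)-1-[2-methoxy-4,6-bis(methoxymethoxy)phenyl]prop-2-en-1-one, via aldol adduct 5 (not isolated)
Conditions: KOH (50% aq, 6 equiv), EtOH/THF (3:1), rt
Reagents that add atoms: none
Why: Claisen–Schmidt condensation, in which the enolate of the methyl ketone adds to the non-enolisable aldehyde and aldol 5 loses hydroxide by E1cB, should give the thermodynamically favoured E enone while acetals, ketal and aryl bromide are inert to hydroxide.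

Step 4
Reactants: 6 (E)-3-(7-bromo-2,2-diphenyl-1,3-benzodioxol-5-yl)-1-[2-methoxy-4,6-bis(methoxymethoxy)phenyl]prop-2-en-1-one
Product: 9 3-(3-bromo-4,5-dihydroxyphenyl)-7-hydroxy-5-methoxy-4H-chromen-4-one, via methoxythallation adduct 7 (not isolated), via keto acetal 8 (not isolated)
Conditions: Tl(NO3)3·3H2O (1.15 equiv), MeOH/CH(OMe)3 (3:1), rt; filter; then 6 M HCl (aq)/MeOH (1:3), reflux
Reagents that add atoms: none
Why: Anti methoxythallation of the enone places methoxide at the benzylic carbon and trivalent thallium at the α-carbon (adduct 7); the C–Tl bond then ionises with 1,2-migration of ring B from Cβ to Cα through a phenonium-type transition state, thallium leaves as TlNO3 and methanol captures the oxocarbenium ion to give acetal 8, which is the known oxidative rearrangement of chalcones and the laboratory counterpart of the 2→3 aryl shift of isoflavone synthase. In the acid stage the two MOM ethers and the diphenylmethylene ketal are solvolysed (formaldehyde being trapped as dimethoxymethane), and the freed 2-hydroxyl of ring A attacks the oxocarbenium ion derived from the acetal in a 6-exo-trig closure of ring C (O1–C2), after which loss of methanol gives the aromatic 4-pyranone. The stereocentre at C3 of 8 is formed racemic and is destroyed in this elimination, so no configuration has to be controlled. The selectivity needed is migration of ring B and not of ring A or hydride: the dioxole keeps the para oxygen of ring B planar and donating, while the 2,6-dioxygenated aroyl group is too hindered to form the hemiketal from which ring A could migrate. Aurone or flavanone formation is excluded because the 2-oxygen of ring A stays masked until the acid stage, and ring closure can use only this oxygen because the other ortho position carries the methyl ether.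

Step 5
Reactants: 9 3-(3-bromo-4,5-dihydroxyphenyl)-7-hydroxy-5-methoxy-4H-chromen-4-one
Product: 10 3-[3,4-bis(acetyloxy)-5-bromophenyl]-5-methoxy-4-oxo-4H-chromen-7-yl acetate
Conditions: Ac2O (6 equiv), pyridine, DMAP (5 mol%), rt
Reagents that add atoms: acetic anhydride, CC(=O)OC(C)=O
Why: DMAP-catalysed O-acylation of all three phenols should give a triacetate that no longer carries acidic protons able to protodestannylate the allylstannane, is less electron-rich at the C–Br bond, and can later be unmasked without acid.

Step 6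
Reactants: 10 3-[3,4-bis(acetyloxy)-5-bromophenyl]-5-methoxy-4-oxo-4H-chromen-7-yl acetate
Product: 11 3-[3,4-bis(acetyloxy)-5-(3-methylbut-2-en-1-yl)phenyl]-5-methoxy-4-oxo-4H-chromen-7-yl acetate
Conditions: tributyl(3-methylbut-2-en-1-yl)stannane (1.5 equiv), Pd(PPh3)4 (5 mol%), DMF (degassed), 90 °C
Reagents that add atoms: tributyl(3-methylbut-2-en-1-yl)stannane, CCCC[Sn](CCCC)(CCCC)CC=C(C)C
Why: Migita–Kosugi–Stille coupling, in which zerovalent palladium inserts into the C–Br bond, the prenyl group is transferred from tin and reductive elimination takes place at the unhindered CH2 terminus of the allyl ligand, should give the linear prenyl arene under neutral conditions that leave the aryl acetates and the pyranone untouched.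

Step 7
Reactants: 11 3-[3,4-bis(acetyloxy)-5-(3-methylbut-2-en-1-yl)phenyl]-5-methoxy-4-oxo-4H-chromen-7-yl acetate
Product: 12 glisoflavone, 3-[3,4-dihydroxy-5-(3-methylbut-2-en-1-yl)phenyl]-7-hydroxy-5-methoxy-4H-chromen-4-one
Conditions: K2CO3 (0.3 equiv), MeOH (degassed), Ar, 0 °C → rt; then sat. NH4Cl (aq)
Reagents that add atoms: none
Why: Carbonate-catalysed transesterification with methanol should cleave the three aryl acetates (phenoxide is the better leaving group) at or below room temperature, and because no acid is present the prenyl alkene next to the freed 4'-hydroxyl cannot cyclise to a chroman or add HX; the product has no stereocentre.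

**Compound list**

1 | 1-(2,4-dihydroxy-6-methoxyphenyl)ethan-1-one | COc1cc(O)cc(O)c1C(C)=O | starting material
2 | 1-[2-methoxy-4,6-bis(methoxymethoxy)phenyl]ethan-1-one | COCOc1cc(OC)c(C(C)=O)c(OCOC)c1 | intermediate
3 | 3-bromo-4,5-dihydroxybenzaldehyde | O=Cc1cc(O)c(O)c(Br)c1 | starting material
4 | 7-bromo-2,2-diphenyl-1,3-benzodioxole-5-carbaldehyde | O=Cc1cc(Br)c2OC(c3ccccc3)(c3ccccc3)Oc2c1 | intermediate
5 | rac-3-(7-bromo-2,2-diphenyl-1,3-benzodioxol-5-yl)-3-hydroxy-1-[2-methoxy-4,6-bis(methoxymethoxy)phenyl]propan-1-one (aldol adduct, racemic) | COCOc1cc(OC)c(C(=O)CC(O)c2cc(Br)c3OC(c4ccccc4)(c4ccccc4)Oc3c2)c(OCOC)c1 | intermediate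
6 | (E)-3-(7-bromo-2,2-diphenyl-1,3-benzodioxol-5-yl)-1-[2-methoxy-4,6-bis(methoxymethoxy)phenyl]prop-2-en-1-one | COCOc1cc(OC)c(C(=O)/C=C/c2cc(Br)c3OC(c4ccccc4)(c4ccccc4)Oc3c2)c(OCOC)c1 | intermediate
7 | rac-(2R,3R)-3-(7-bromo-2,2-diphenyl-1,3-benzodioxol-5-yl)-2-(dinitratothallio)-3-methoxy-1-[2-methoxy-4,6-bis(methoxymethoxy)phenyl]propan-1-one (anti adduct, racemic, one enantiomer drawn) | COCOc1cc(OC)c(C(=O)[C@H]([Tl](O[N+](=O)[O-])O[N+](=O)[O-])[C@H](OC)c2cc(Br)c3OC(c4ccccc4)(c4ccccc4)Oc3c2)c(OCOC)c1 | intermediate
8 | rac-2-(7-bromo-2,2-diphenyl-1,3-benzodioxol-5-yl)-3,3-dimethoxy-1-[2-methoxy-4,6-bis(methoxymethoxy)phenyl]propan-1-one (racemic at C2) | COCOc1cc(OC)c(C(=O)C(C(OC)OC)c2cc(Br)c3OC(c4ccccc4)(c4ccccc4)Oc3c2)c(OCOC)c1 | intermediate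
9 | 3-(3-bromo-4,5-dihydroxyphenyl)-7-hydroxy-5-methoxy-4H-chromen-4-one | COc1cc(O)cc2occ(-c3cc(Br)c(O)c(O)c3)c(=O)c12 | intermediate
10 | 3-[3,4-bis(acetyloxy)-5-bromophenyl]-5-methoxy-4-oxo-4H-chromen-7-yl acetate | COc1cc(OC(C)=O)cc2occ(-c3cc(Br)c(OC(C)=O)c(OC(C)=O)c3)c(=O)c12 | intermediate
11 | 3-[3,4-bis(acetyloxy)-5-(3-methylbut-2-en-1-yl)phenyl]-5-methoxy-4-oxo-4H-chromen-7-yl acetate | COc1cc(OC(C)=O)cc2occ(-c3cc(CC=C(C)C)c(OC(C)=O)c(OC(C)=O)c3)c(=O)c12 | intermediate
12 | glisoflavone, 3-[3,4-dihydroxy-5-(3-methylbut-2-en-1-yl)phenyl]-7-hydroxy-5-methoxy-4H-chromen-4-one (achiral) | COc1cc(O)cc2occ(-c3cc(O)c(O)c(CC=C(C)C)c3)c(=O)c12 | target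

**Count and risks**

Total step count: 7. Longest linear sequence: 6 (step 1 or step 2, then steps 3 to 7).

Steps most likely to fail:

1. Step 4. The wrong group could migrate (ring A or hydride), the electron-rich ring A could be over-oxidised by trivalent thallium, or the ketal could be cleaved incompletely. Fallback: from chalcone 6, nucleophilic epoxidation (H2O2, NaOH, MeOH/THF, 0 °C) would give the racemic trans-epoxide F1. BF3·OEt2 in CH2Cl2 at −20 °C would open it at the benzylic carbon and induce a 1,2-shift of the aroyl group (Meinwald-type rearrangement) to the 2-aryl-3-oxopropanal F2, in which ring B again sits on the future C3. The same hot HCl/MeOH treatment would then cleave the protecting groups and cyclise F2, returning to the route at compound 9.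

2. Step 6. The prenyl group could be transferred through its tertiary terminus (branched isomer), the stannane could be protodestannylated, or oxidative addition next to the acetoxy group could be slow. Fallback: from triacetate 10, Stille coupling with allyltributylstannane (Pd(PPh3)4, DMF, 90 °C), which has no such regiochemical ambiguity, would give the allyl arene F3. Olefin cross-metathesis with 2-methylbut-2-ene (second-generation Grubbs catalyst, CH2Cl2, 40 °C) would convert the allyl into the prenyl group and return to the route at compound 11.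

3. Step 7. The catecholate could be oxidised by air, or methoxide could add at C2 and open the pyranone during the basic unmasking. Fallback: from triol 9, silylation (TBSCl, imidazole, DMF) would give the tris(tert-butyldimethylsilyl) ether F4, and the same Stille prenylation would give the prenylated tris-silyl ether F5. Fluoride buffered with acetic acid (Bu4NF/AcOH, THF, 0 °C) would then release compound 12 at near-neutral pH.

**Further compounds**

F1 | step 4 | rac-trans-[3-(7-bromo-2,2-diphenyl-1,3-benzodioxol-5-yl)oxiran-2-yl][2-methoxy-4,6-bis(methoxymethoxy)phenyl]methanone (racemic, one enantiomer drawn) | COCOc1cc(OC)c(C(=O)[C@H]5O[C@@H]5c2cc(Br)c3OC(c4ccccc4)(c4ccccc4)Oc3c2)c(OCOC)c1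
F2 | step 4 | rac-2-(7-bromo-2,2-diphenyl-1,3-benzodioxol-5-yl)-3-[2-methoxy-4,6-bis(methoxymethoxy)phenyl]-3-oxopropanal | COCOc1cc(OC)c(C(=O)C(C=O)c2cc(Br)c3OC(c4ccccc4)(c4ccccc4)Oc3c2)c(OCOC)c1
F3 | step 6 | 3-[3,4-bis(acetyloxy)-5-(prop-2-en-1-yl)phenyl]-5-methoxy-4-oxo-4H-chromen-7-yl acetate | COc1cc(OC(C)=O)cc2occ(-c3cc(CC=C)c(OC(C)=O)c(OC(C)=O)c3)c(=O)c12
F4 | step 7 | 3-{3-bromo-4,5-bis[(tert-butyldimethylsilyl)oxy]phenyl}-7-[(tert-butyldimethylsilyl)oxy]-5-methoxy-4H-chromen-4-one | COc1cc(O[Si](C)(C)C(C)(C)C)cc2occ(-c3cc(Br)c(O[Si](C)(C)C(C)(C)C)c(O[Si](C)(C)C(C)(C)C)c3)c(=O)c12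
F5 | step 7 | 3-{3,4-bis[(tert-butyldimethylsilyl)oxy]-5-(3-methylbut-2-en-1-yl)phenyl}-7-[(tert-butyldimethylsilyl)oxy]-5-methoxy-4H-chromen-4-one | COc1cc(O[Si](C)(C)C(C)(C)C)cc2occ(-c3cc(CC=C(C)C)c(O[Si](C)(C)C(C)(C)C)c(O[Si](C)(C)C(C)(C)C)c3)c(=O)c12
A1 | direct plan | 1,5-dibromo-2,3-bis(methoxymethoxy)benzene | COCOc1cc(Br)cc(Br)c1OCOC
A2 | direct plan | 2-chloro-1-[3,4-bis(methoxymethoxy)-5-(3-methylbut-2-en-1-yl)phenyl]ethan-1-one | COCOc1cc(C(=O)CCl)cc(CC=C(C)C)c1OCOC
A3 | direct plan | 2-hydroxy-6-methoxy-4-(methoxymethoxy)benzaldehyde | COCOc1cc(O)c(C=O)c(OC)c1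
A4 | direct plan | 2-{2-[3,4-bis(methoxymethoxy)-5-(3-methylbut-2-en-1-yl)phenyl]-2-oxoethoxy}-6-methoxy-4-(methoxymethoxy)benzaldehyde | COCOc1cc(OC)c(C=O)c(OCC(=O)c2cc(CC=C(C)C)c(OCOC)c(OCOC)c2)c1
A5 | direct plan | rac-3-[3,4-bis(methoxymethoxy)-5-(3-methylbut-2-en-1-yl)phenyl]-3-hydroxy-5-methoxy-7-(methoxymethoxy)chroman-4-one | COCOc1cc(OC)c2c(c1)OCC(O)(c1cc(CC=C(C)C)c(OCOC)c(OCOC)c1)C2=O
A6 | direct plan | 3-[3,4-bis(methoxymethoxy)-5-(3-methylbut-2-en-1-yl)phenyl]-5-methoxy-7-(methoxymethoxy)-4H-chromen-4-one | COCOc1cc(OC)c2c(c1)occ(-c1cc(CC=C(C)C)c(OCOC)c(OCOC)c1)c2=O
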